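Watch the partner.

| flask | starting material | partner | temperature | remark | time |
|---|---|---|---|---|---|
| Wednesday's | 0.050 M | 0.10 M | 110 °C | the very flask that is asked about, followed so far |  |
| Tuesday's | 0.10 M | 0.10 M | 95 °C | run made earlier |  |
| flask | 0.050 M | 0.100 M | 110 °C |  | 20 h |

| run | time / h | target / % |
|---|---|---|
| Wednesday's | 2.00 | 13.4 |
| Wednesday's | 6.00 | 18.7 |
| Wednesday's | 10.0 | 20.6 |
| Wednesday's | 15.0 | 19.4 |
| Tuesday's | 1.00 | 5.3 |
| Tuesday's | 2.00 | 11.7 |
| Tuesday's | 3.00 | 13.5 |
| Tuesday's | 4.00 | 14.3 |

(standard deviation of a reading: 1 percentage point)

- green: at 20 h add partner, 50.0% of the amount charged, then wait 40 h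
- ochre: at 20 h raise the temperature by 25 K, then wait 40 h
- blue: at 20 h take out 90% of the target then present, then wait 40 h
- amber: change nothing and wait 40 h more

- target taken out counts as made
- additions bring no volume worth counting

* target, in percent of the starting material first charged, at 20 h
* which option adds most target ("none" when 2 percentage points or less is all one gets) (green / ochre / blue / amber / none)
* target present, with what was taken out counted in, in percent of the starting material first charged, after ochre
* target present, with what was taken out counted in, in percent of the starting material first charged, after amber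

I build Wednesday's flask one process at a time. With the main step alone, starting material + partner → target, and with partner held constant (pseudo-first-order), the first reading y at time t gives a rate constant r:

r = −ln(1 − y)/t = 0.0719 h⁻¹

That rate would carry this flask to 76.3% by 20 h. But the late readings stand at 20.6% and 19.4%, so I add a rival path that takes starting material without partner, and I replace the flat end of the readings by its mean, ȳ = 20.0%, which is less than the main step alone gives. Target against everything else, per mole per litre of partner c, is then my selectivity factor S:

S = ȳ/((1 − ȳ)·c) = 2.50 M⁻¹, so that y = Sc/(1 + Sc)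

Last comes the rest. I can't tell from the readings, with their scatter of 1 percentage point, whether the remainder is lost or simulated, so I reckon on a store and let y rise to the level that S gives for a new c, which is my guess, S being read at a single c. Green is then the option that moves c, while blue leaves c alone and so leaves my split as it is; counting the partner as charged, green takes c to 0.150 M:

y = 27.3%

So I expect about 20.0% at 20 h and name green.

The forecast, from the same runs, says “The simplest reading is a reversible reaction” and gives 20% now, 26% after ochre, 20% after amber, and blue as best. We part on the best option.

The flask gives 20.6% now, 24.3% after ochre and 24.0% after amber.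

    partner → decomposed reagent (k = 0.0258 h⁻¹, Ea = 119 kJ mol⁻¹)
    intermediate C → side product (k = 0.0675 h⁻¹, Ea = 129 kJ mol⁻¹)
    starting material ⇌ intermediate B (K = 21.3, k = 0.780 h⁻¹, Ea = 130 kJ mol⁻¹, ΔH = −78.0 kJ mol⁻¹)
    starting material + partner → target (k = 2.10 M⁻¹ h⁻¹, Ea = 71.0 kJ mol⁻¹)
    starting material → intermediate A (k = 0.204 h⁻¹, Ea = 124 kJ mol⁻¹)
    starting material ⇌ dormant form (K = 0.410, k = 0.765 h⁻¹, Ea = 106 kJ mol⁻¹, ΔH = −60.0 kJ mol⁻¹)
    partner + intermediate A → intermediate C (k = 7.64 M⁻¹ h⁻¹, Ea = 93.0 kJ mol⁻¹)
    (constants at 110 °C)

Green adds 6.9 points, the most, while blue adds 3.4 points. My S gave a gain of 7.3 points, although the flask's partner at 20.0 h is 45% of its charge, below the charge I counted. Intermediate B, the resting state of the starting material in this flask, holds 52.6% at 20.0 h. The neighbouring flask has 0.40 M of partner, where the same S gives 50.0%, and that flask holds 53.9% of target at 20.0 h.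

The data were computed for substances that don't exist.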